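**Plan**
- Retrosynthetic cuts, in order: ring C hydroxyquinone ← resorcinol (C11–H oxidised last); C5–C10 and C6–C7 (one cycloaddition that also makes the 20,7-lactone); C7–C8 (formyl); C1–C10 (enolate alkylation); C12–C13 and C8–C14 (ring C).
- Feature used by the key step: ring C (C8, C9, C11–C14) carries oxygen at C12 and C14 on either side of the isopropyl-bearing C13, i.e. it is an oxidised 2-alkylresorcinol. A cyclobutenone (C12, C8, C9, C11) and a siloxyalkyne (C13, C14) give exactly this arene, with the two oxygens already differentiated (free OH at C12, silyl ether at C14).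
- Second feature: C7, C8, C9, C10, the C20(=O)–O bridge and C5–C6 form an arene-fused 2-oxabicyclo[2.2.2]octene, the adduct of a 2-benzopyran-3-one with the C5=C6 alkene tethered through C1–C4.
- Forward order: ring C (step 3) → tether on C10 → C7 formyl ortho to O14 → rings A and B plus the lactone in one intramolecular Diels–Alder step → C6–B to C6–OH → ring C to the hydroxyquinone.
- Stereochemistry: C4 from a Sharpless epoxidation relayed by a stereospecific epoxide-to-aldehyde 1,2-shift; C5, C6, C7, C10 from the cycloaddition (E-alkenylboronate, lactone bridge, C4 control); O6 by retentive C–B oxidation.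

Key step: step 3

Assumption: abietane numbering is used for ring positions throughout; 3-ethoxycyclobut-2-en-1-one, 2-(trimethylsilyl)ethyl acetate, 5-chloropent-1-yne and bis(pinacolato)borylmethane are taken as catalogue chemicals, and MABR is pre-formed from AlMe3 and 4-bromo-2,6-di-tert-butylphenol.

Abbreviations: TMSE = 2-(trimethylsilyl)ethyl; TIPS = tri(propan-2-yl)silyl; TBS = tert-butyl(dimethyl)silyl; MOM = methoxymethyl; Bpin = 4,4,5,5-tetramethyl-1,3,2-dioxaborolan-2-yl.

**Step 1**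
Reactants: 1 ethyl 2-methylpropanoate
Product: 3 triisopropyl[(3-methylbut-1-yn-1-yl)oxy]silane, via lithium ynolate 2 (not isolated)
Conditions: CH2Br2, LiTMP, THF, −78 °C; LiHMDS; n-BuLi, −78 °C → rt; TIPSCl, −78 → 0 °C
Reagents that add atoms: dibromomethane, BrCBr; chlorotri(propan-2-yl)silane, CC(C)[Si](Cl)(C(C)C)C(C)C
Why: Kowalski ester homologation: LiCHBr2 adds to the ester, the dibromo enolate undergoes Br/Li exchange and 1,2-shift to the lithium ynolate, and O-silylation with the bulky TIPS group gives a storable siloxyalkyne.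

**Step 2**
Reactants: 4 3-ethoxycyclobut-2-en-1-one; 5 2-(trimethylsilyl)ethyl acetate
Product: 7 TMSE 2-(3-oxocyclobut-1-en-1-yl)acetate, via carbinol adduct 6 (not isolated)
Conditions: LDA, THF, −78 °C (enolate of 5), then 4; 1 M HCl, 0 °C
Reagents that add atoms: water, O
Why: Stork–Danheiser-type carbonyl transposition: 1,2-addition of the ester enolate to the vinylogous ester, then acid-promoted loss of water and hydrolysis of the enol ether gives the 3-substituted cyclobutenone (ring carbons = C12, C8, C9, C11).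

**Step 3**
Reactants: 7 TMSE 2-(3-oxocyclobut-1-en-1-yl)acetate; 3 triisopropyl[(3-methylbut-1-yn-1-yl)oxy]silane
Product: 12 TMSE 2-[3-hydroxy-4-isopropyl-5-(TIPS-oxy)phenyl]acetate, via vinylketene 8 (not isolated), via vinylcyclobutenone 9 (not isolated), via dienylketene 10 (not isolated), via cyclohexadienone 11 (not isolated)
Conditions: PhMe, 80 → 110 °C
Reagents that add atoms: none
Why: Danheiser benzannulation: thermal 4π opening of 7 gives vinylketene 8, which adds the siloxyalkyne in a regioselective [2+2] (C13 to the ketene carbon C12, C14 to C8); cyclobutenone 9 opens to dienylketene 10, which closes and tautomerises to the phenol. The closest known reaction type is the cyclobutenone/siloxyalkyne aromatic annulation that gives 2-alkylresorcinol mono-silyl ethers. Ring C closes by a thermal disrotatory 6π electrocyclisation (C11–C12) of the dienylketene, so the net result is insertion of the alkyne between C12 and C8 with new bonds C12–C13 and C8–C14. No stereocentre is formed. The only selectivity needed is the regiochemistry of the [2+2], which the polarisation of the ynol ether secures (nucleophilic carbon to the ketene carbonyl), placing OH, isopropyl and OSi on C12, C13 and C14. The two ring-C oxygens emerge differentiated, which later lets O14 alone direct the C7 carbon to C8.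

**Step 4**
Reactants: 12 TMSE 2-[3-hydroxy-4-isopropyl-5-(TIPS-oxy)phenyl]acetate
Product: 13 TMSE 2-[3-(methoxymethoxy)-4-isopropyl-5-(TIPS-oxy)phenyl]acetate
Conditions: MOMCl, iPr2NEt, CH2Cl2, 0 °C → rt
Reagents that add atoms: chloromethyl methyl ether, COCCl
Why: O-alkylation of the only free phenol (O12) caps it with a base-stable, acid-labile group so that only O14 can direct the later formylation.

**Step 5**
Reactants: 14 5-chloropent-1-yne
Product: 16 (2E)-6-chloro-3-methylhex-2-en-1-ol, via alkenylalane 15 (not isolated)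
Conditions: AlMe3, Cp2ZrCl2 (cat.), CH2Cl2, rt; then (CH2O)n, THF, 0 °C → rt
Reagents that add atoms: trimethylaluminium, C[Al](C)C; paraformaldehyde, C=O
Why: Negishi zirconium-catalysed carboalumination adds Me–Al syn across the terminal alkyne (Me to the internal carbon) and the alkenylalane traps formaldehyde with retention, giving the E-trisubstituted allylic alcohol.

**Step 6**
Reactants: 16 (2E)-6-chloro-3-methylhex-2-en-1-ol
Product: 17 [(2R,3R)-3-(3-chloropropyl)-3-methyloxiran-2-yl]methanol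
Conditions: Ti(OiPr)4 (cat.), D-(−)-diethyl tartrate (cat.), t-BuOOH, 4 Å MS, CH2Cl2, −20 °C
Reagents that add atoms: tert-butyl hydroperoxide, CC(C)(C)OO
Why: Sharpless asymmetric epoxidation of a geraniol-type allylic alcohol; the D-(−)-tartrate catalyst should deliver oxygen to the face that gives the (2R,3R) epoxide.

**Step 7**
Reactants: 17 [(2R,3R)-3-(3-chloropropyl)-3-methyloxiran-2-yl]methanol
Product: 18 tert-butyl{[(2R,3R)-3-(3-chloropropyl)-3-methyloxiran-2-yl]methoxy}dimethylsilane
Conditions: TBSCl, imidazole, DMF, rt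
Reagents that add atoms: tert-butyl(chloro)dimethylsilane, CC(C)(C)[Si](C)(C)Cl
Why: Standard silylation of the primary alcohol provides the epoxy silyl ether needed for the rearrangement.

**Step 8**
Reactants: 18 tert-butyl{[(2R,3R)-3-(3-chloropropyl)-3-methyloxiran-2-yl]methoxy}dimethylsilane
Product: 19 (2R)-2-(TBS-oxymethyl)-5-chloro-2-methylpentanal
Conditions: MABR (2 equiv), CH2Cl2, −78 °C
Reagents that add atoms: none
Why: Organoaluminium-promoted epoxy silyl ether rearrangement: the bulky Lewis acid ionises the tertiary C–O bond and the siloxymethyl group migrates anti to it (inversion at the tertiary carbon), so the epoxide chirality is transferred to the quaternary C4 with the old C2 becoming the aldehyde (future C5).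

**Step 9**
Reactants: 19 (2R)-2-(TBS-oxymethyl)-5-chloro-2-methylpentanal
Product: 20 tert-butyl{[(2S,3E)-2-(3-chloropropyl)-2-methyl-4-(Bpin)but-3-en-1-yl]oxy}dimethylsilane
Conditions: CH2(Bpin)2, LiTMP, THF, 0 °C; then 19, −78 °C → rt
Reagents that add atoms: bis(pinacolato)borylmethane, CC1(C)OB(CB2OC(C)(C)C(C)(C)O2)OC1(C)C
Why: Boron–Wittig olefination: the lithiated geminal bis(boronate) adds to the non-enolisable aldehyde and syn B–O elimination gives the E-alkenylboronate (C5=C6), with the quaternary centre untouched.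

**Step 10**
Reactants: 20 tert-butyl{[(2S,3E)-2-(3-chloropropyl)-2-methyl-4-(Bpin)but-3-en-1-yl]oxy}dimethylsilane
Product: 21 tert-butyl{[(2S,3E)-2-(3-iodopropyl)-2-methyl-4-(Bpin)but-3-en-1-yl]oxy}dimethylsilane
Conditions: NaI, acetone, reflux
Reagents that add atoms: sodium iodide, [Na+].[I-]
Why: Finkelstein exchange converts the inert primary chloride into the iodide needed for enolate alkylation.

**Step 11**
Reactants: 13 TMSE 2-[3-(methoxymethoxy)-4-isopropyl-5-(TIPS-oxy)phenyl]acetate; 21 tert-butyl{[(2S,3E)-2-(3-iodopropyl)-2-methyl-4-(Bpin)but-3-en-1-yl]oxy}dimethylsilane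
Product: 22 TMSE (6S,7E)-2-[3-(methoxymethoxy)-4-isopropyl-5-(TIPS-oxy)phenyl]-6-(TBS-oxymethyl)-6-methyl-8-(Bpin)oct-7-enoate (C2 epimers)
Conditions: LDA, THF, −78 °C; then 21, DMPU, −78 → 0 °C
Reagents that add atoms: none
Why: SN2 alkylation of the arylacetate enolate with the primary iodide forms C10–C1; the new C10 centre is formed as an epimer mixture, which does not matter because C10 becomes sp2 in step 16.

**Step 12**
Reactants: 22 TMSE (6S,7E)-2-[3-(methoxymethoxy)-4-isopropyl-5-(TIPS-oxy)phenyl]-6-(TBS-oxymethyl)-6-methyl-8-(Bpin)oct-7-enoate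
Product: 23 TMSE (6S,7E)-6-(hydroxymethyl)-2-[3-(methoxymethoxy)-4-isopropyl-5-(TIPS-oxy)phenyl]-6-methyl-8-(Bpin)oct-7-enoate
Conditions: CSA (cat.), MeOH/CH2Cl2, 0 °C
Reagents that add atoms: none
Why: Acid-catalysed methanolysis removes the primary alkyl TBS ether while the aryl TIPS ether, aryl MOM ether, TMSE ester and pinacol boronate should survive.

**Step 13**
Reactants: 23 TMSE (6S,7E)-6-(hydroxymethyl)-2-[3-(methoxymethoxy)-4-isopropyl-5-(TIPS-oxy)phenyl]-6-methyl-8-(Bpin)oct-7-enoate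
Product: 24 TMSE (6S,7E)-6-formyl-2-[3-(methoxymethoxy)-4-isopropyl-5-(TIPS-oxy)phenyl]-6-methyl-8-(Bpin)oct-7-enoate
Conditions: Dess–Martin periodinane, NaHCO3, CH2Cl2, rt
Reagents that add atoms: none
Why: Dess–Martin oxidation, done while no free phenol is present, turns the C19 arm into a small planar non-enolisable formyl group that is meant to take the axial site in step 16.

**Step 14**
Reactants: 24 TMSE (6S,7E)-6-formyl-2-[3-(methoxymethoxy)-4-isopropyl-5-(TIPS-oxy)phenyl]-6-methyl-8-(Bpin)oct-7-enoate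
Product: 25 (6S,7E)-6-formyl-2-[3-hydroxy-5-(methoxymethoxy)-4-isopropylphenyl]-6-methyl-8-(Bpin)oct-7-enoic acid
Conditions: TBAF, THF, 0 °C → rt; pH 4 work-up
Reagents that add atoms: none
Why: Fluoride cleaves the aryl silyl ether and the TMSE ester (loss of Me3SiF and ethene) in one operation, freeing O14–H and the C20 acid.

**Step 15**
Reactants: 25 (6S,7E)-6-formyl-2-[3-hydroxy-5-(methoxymethoxy)-4-isopropylphenyl]-6-methyl-8-(Bpin)oct-7-enoic acid
Product: 26 (6S,7E)-6-formyl-2-[2-formyl-3-hydroxy-5-(methoxymethoxy)-4-isopropylphenyl]-6-methyl-8-(Bpin)oct-7-enoic acid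
Conditions: MgCl2, Et3N (excess), (CH2O)n, MeCN, reflux
Reagents that add atoms: paraformaldehyde, C=O
Why: Casnati–Skattebøl formylation: the magnesium phenoxide of O14 delivers formaldehyde only to its free ortho carbon C8 (C13 is blocked, O12 is capped) and a second formaldehyde oxidises the hydroxymethyl intermediate, installing C7.

**Step 16**
Reactants: 26 (6S,7E)-6-formyl-2-[2-formyl-3-hydroxy-5-(methoxymethoxy)-4-isopropylphenyl]-6-methyl-8-(Bpin)oct-7-enoic acid
Product: 28 14-acetoxy-12-(methoxymethoxy)-19-oxo-6α-(Bpin)abieta-8,11,13-trien-20,7β-olide, via benzopyranone 27 (not isolated)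
Conditions: Ac2O, PhMe, 110 °C, high dilution
Reagents that add atoms: acetic anhydride, CC(=O)OC(C)=O
Why: Acetic anhydride acetylates O14 and dehydrates the o-formyl arylacetic acid to the o-quinoid 2-benzopyran-3-one 27, which undergoes intramolecular Diels–Alder addition of the tethered alkene; addition across C7/C10 makes the lactone the bridge (O7 and C20 cis), the tether length fixes C5 to C10 (the donor terminus of the diene meeting the carbon β to boron), the E-alkene puts C4 and boron trans (5α-H, 6α-B), the quaternary C4 disfavours the tether-endo mode, and the formyl group, smaller than methyl, should take the axial site over the lactone carbonyl, setting C5, C6, C7 and C10 relative to C4.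

**Step 17**
Reactants: 28 14-acetoxy-12-(methoxymethoxy)-19-oxo-6α-(Bpin)abieta-8,11,13-trien-20,7β-olide
Product: 30 6α,14,19-trihydroxy-12-(methoxymethoxy)abieta-8,11,13-trien-20,7β-olide, via C19 carbinol 29 (not isolated)
Conditions: NaBH4, THF/MeOH, −20 °C; then NaBO3·4H2O, THF/H2O, 0 °C → rt
Reagents that add atoms: sodium perborate, O=BO[O-].[Na+]
Why: Borohydride reduces only the aldehyde (hindered bridged lactone untouched), then perborate oxidises the C–B bond with retention to the 6α-alcohol and its mild basicity cleaves the aryl acetate.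

**Step 18**
Reactants: 30 6α,14,19-trihydroxy-12-(methoxymethoxy)abieta-8,11,13-trien-20,7β-olide
Product: 31 6α,12,14,19-tetrahydroxyabieta-8,11,13-trien-20,7β-olide
Conditions: aq. HCl (3 M), THF, 40 °C, under argon
Reagents that add atoms: none
Why: Acid hydrolysis of the aryl MOM acetal frees the resorcinol; acid is chosen over hydrogenolysis because the benzylic C7–O lactone bond would be at risk under Pd/H2.

**Step 19**
Reactants: 31 6α,12,14,19-tetrahydroxyabieta-8,11,13-trien-20,7β-olide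
Product: 32 (4S,5S,6R,7R,10R)-6α,12,19-trihydroxy-11,14-dioxoabieta-8,12-dien-20,7β-olide (target)
Conditions: Fremy's salt, KH2PO4 buffer, acetone/H2O, rt
Reagents that add atoms: potassium nitrosodisulfonate, [K+].[K+].[O-]S(=O)(=O)N([O])S(=O)(=O)[O-]
Why: Teuber oxidation: the phenoxyl radical is oxygenated at the only unsubstituted ring carbon C11 (para to O14), giving the 2-hydroxy-1,4-benzoquinone (the same tautomeric system results if O12 reacts first), with the aliphatic alcohols and lactone unaffected.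

**Compound list**
1 | ethyl 2-methylpropanoate | CCOC(=O)C(C)C | starting material
2 | lithium 3-methylbut-1-yn-1-olate | CC(C)C#C[O-].[Li+] | intermediate (not isolated)
3 | triisopropyl[(3-methylbut-1-yn-1-yl)oxy]silane | CC(C)C#CO[Si](C(C)C)(C(C)C)C(C)C | intermediate
4 | 3-ethoxycyclobut-2-en-1-one | CCOC1=CC(=O)C1 | starting material
5 | 2-(trimethylsilyl)ethyl acetate | CC(=O)OCC[Si](C)(C)C | starting material
6 | TMSE 2-(3-ethoxy-1-hydroxycyclobut-2-en-1-yl)acetate (as lithium alkoxide) | CCOC1=CC(O)(CC(=O)OCC[Si](C)(C)C)C1 | intermediate (not isolated)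
7 | TMSE 2-(3-oxocyclobut-1-en-1-yl)acetate | O=C1C=C(CC(=O)OCC[Si](C)(C)C)C1 | intermediate
8 | TMSE 3-methylidene-5-oxopent-4-enoate (vinylketene) | O=C=CC(=C)CC(=O)OCC[Si](C)(C)C | intermediate (not isolated)
9 | TMSE 3-[4-oxo-3-isopropyl-2-(TIPS-oxy)cyclobut-2-en-1-yl]but-3-enoate | C=C(CC(=O)OCC[Si](C)(C)C)C1C(=O)C(C(C)C)=C1O[Si](C(C)C)(C(C)C)C(C)C | intermediate (not isolated)
10 | TMSE 3-methylidene-7-oxo-6-isopropyl-5-(TIPS-oxy)hepta-4,6-dienoate (dienylketene) | O=C=C(C(C)C)C(O[Si](C(C)C)(C(C)C)C(C)C)=CC(=C)CC(=O)OCC[Si](C)(C)C | intermediate (not isolated)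
11 | TMSE 2-[5-oxo-4-isopropyl-3-(TIPS-oxy)cyclohexa-1,3-dien-1-yl]acetate | O=C1CC(CC(=O)OCC[Si](C)(C)C)=CC(O[Si](C(C)C)(C(C)C)C(C)C)=C1C(C)C | intermediate (not isolated)
12 | TMSE 2-[3-hydroxy-4-isopropyl-5-(TIPS-oxy)phenyl]acetate | CC(C)c1c(O)cc(CC(=O)OCC[Si](C)(C)C)cc1O[Si](C(C)C)(C(C)C)C(C)C | intermediate
13 | TMSE 2-[3-(methoxymethoxy)-4-isopropyl-5-(TIPS-oxy)phenyl]acetate | CC(C)c1c(OCOC)cc(CC(=O)OCC[Si](C)(C)C)cc1O[Si](C(C)C)(C(C)C)C(C)C | intermediate
14 | 5-chloropent-1-yne | C#CCCCCl | starting material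
15 | [(1E)-5-chloro-2-methylpent-1-en-1-yl]dimethylalumane | C[Al](C)/C=C(\C)CCCCl | intermediate (not isolated)
16 | (2E)-6-chloro-3-methylhex-2-en-1-ol | OC/C=C(\C)CCCCl | intermediate
17 | [(2R,3R)-3-(3-chloropropyl)-3-methyloxiran-2-yl]methanol | OC[C@H]1O[C@]1(C)CCCCl | intermediate
18 | tert-butyl{[(2R,3R)-3-(3-chloropropyl)-3-methyloxiran-2-yl]methoxy}dimethylsilane | CC(C)(C)[Si](C)(C)OC[C@H]1O[C@]1(C)CCCCl | intermediate
19 | (2R)-2-(TBS-oxymethyl)-5-chloro-2-methylpentanal | ClCCC[C@](C)(CO[Si](C)(C)C(C)(C)C)C=O | intermediate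
20 | tert-butyl{[(2S,3E)-2-(3-chloropropyl)-2-methyl-4-(Bpin)but-3-en-1-yl]oxy}dimethylsilane | ClCCC[C@](C)(CO[Si](C)(C)C(C)(C)C)/C=C/B1OC(C)(C)C(C)(C)O1 | intermediate
21 | tert-butyl{[(2S,3E)-2-(3-iodopropyl)-2-methyl-4-(Bpin)but-3-en-1-yl]oxy}dimethylsilane | ICCC[C@](C)(CO[Si](C)(C)C(C)(C)C)/C=C/B1OC(C)(C)C(C)(C)O1 | intermediate
22 | TMSE (6S,7E)-2-[3-(methoxymethoxy)-4-isopropyl-5-(TIPS-oxy)phenyl]-6-(TBS-oxymethyl)-6-methyl-8-(Bpin)oct-7-enoate, C2 epimers | CC(C)c1c(OCOC)cc(cc1O[Si](C(C)C)(C(C)C)C(C)C)C(CCC[C@](C)(CO[Si](C)(C)C(C)(C)C)/C=C/B1OC(C)(C)C(C)(C)O1)C(=O)OCC[Si](C)(C)C | intermediate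
23 | TMSE (6S,7E)-6-(hydroxymethyl)-2-[3-(methoxymethoxy)-4-isopropyl-5-(TIPS-oxy)phenyl]-6-methyl-8-(Bpin)oct-7-enoate | CC(C)c1c(OCOC)cc(cc1O[Si](C(C)C)(C(C)C)C(C)C)C(CCC[C@](C)(CO)/C=C/B1OC(C)(C)C(C)(C)O1)C(=O)OCC[Si](C)(C)C | intermediate
24 | TMSE (6S,7E)-6-formyl-2-[3-(methoxymethoxy)-4-isopropyl-5-(TIPS-oxy)phenyl]-6-methyl-8-(Bpin)oct-7-enoate | CC(C)c1c(OCOC)cc(cc1O[Si](C(C)C)(C(C)C)C(C)C)C(CCC[C@](C)(C=O)/C=C/B1OC(C)(C)C(C)(C)O1)C(=O)OCC[Si](C)(C)C | intermediate
25 | (6S,7E)-6-formyl-2-[3-hydroxy-5-(methoxymethoxy)-4-isopropylphenyl]-6-methyl-8-(Bpin)oct-7-enoic acid | CC(C)c1c(OCOC)cc(cc1O)C(CCC[C@](C)(C=O)/C=C/B1OC(C)(C)C(C)(C)O1)C(=O)O | intermediate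
26 | (6S,7E)-6-formyl-2-[2-formyl-3-hydroxy-5-(methoxymethoxy)-4-isopropylphenyl]-6-methyl-8-(Bpin)oct-7-enoic acid | CC(C)c1c(OCOC)cc(C(CCC[C@](C)(C=O)/C=C/B2OC(C)(C)C(C)(C)O2)C(=O)O)c(C=O)c1O | intermediate
27 | 8-acetoxy-6-(methoxymethoxy)-7-isopropyl-4-[(4S,5E)-4-formyl-4-methyl-6-(Bpin)hex-5-en-1-yl]-3H-2-benzopyran-3-one | O=C1OC=C2C(OC(C)=O)=C(C(C)C)C(OCOC)=CC2=C1CCC[C@](C)(C=O)/C=C/B1OC(C)(C)C(C)(C)O1 | intermediate (not isolated)
28 | 14-acetoxy-12-(methoxymethoxy)-19-oxo-6α-(Bpin)abieta-8,11,13-trien-20,7β-olide (5α-H, 10β-C20, 4β-CHO) | CC(C)c1c(OCOC)cc2c(c1OC(C)=O)[C@H]1OC(=O)[C@@]23CCC[C@](C)(C=O)[C@@H]3[C@H]1B1OC(C)(C)C(C)(C)O1 | intermediate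
29 | 14-acetoxy-19-hydroxy-12-(methoxymethoxy)-6α-(Bpin)abieta-8,11,13-trien-20,7β-olide | CC(C)c1c(OCOC)cc2c(c1OC(C)=O)[C@H]1OC(=O)[C@@]23CCC[C@](C)(CO)[C@@H]3[C@H]1B1OC(C)(C)C(C)(C)O1 | intermediate (not isolated)
30 | 6α,14,19-trihydroxy-12-(methoxymethoxy)abieta-8,11,13-trien-20,7β-olide | CC(C)c1c(OCOC)cc2c(c1O)[C@H]1OC(=O)[C@@]23CCC[C@](C)(CO)[C@@H]3[C@H]1O | intermediate
31 | 6α,12,14,19-tetrahydroxyabieta-8,11,13-trien-20,7β-olide | CC(C)c1c(O)cc2c(c1O)[C@H]1OC(=O)[C@@]23CCC[C@](C)(CO)[C@@H]3[C@H]1O | intermediate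
32 | (4S,5S,6R,7R,10R)-6α,12,19-trihydroxy-11,14-dioxoabieta-8,12-dien-20,7β-olide | CC(C)C1=C(O)C(=O)C2=C(C1=O)[C@H]1OC(=O)[C@@]23CCC[C@](C)(CO)[C@@H]3[C@H]1O | target

**Counts**
Total steps: 19. Longest linear sequence: 15 (steps 5–19, from 5-chloropent-1-yne).

**Steps most likely to fail**

Step 16. What may go wrong: weak discrimination between the two faces defined by C4 (formyl versus methyl in the axial site), closure through the tether-endo (cis-fused) geometry, or oligomerisation of the o-quinoid pyranone before it cyclises. Fallback, from 24 back to 28: the control element is changed from formyl to the smaller, rod-shaped cyano group, whose preference for the axial site over methyl is far larger. Aldehyde 24 is converted in one operation (hydroxylamine-O-sulfonic acid) into the 6-cyano ester F1. Fluoride deprotection gives the cyano phenol acid F2, magnesium-mediated ortho-formylation gives the cyano formyl acid F3, and the same acetic anhydride cycloaddition gives the 19-nitrile adduct F4. Hydrozirconation of the nitrile with Schwartz's reagent and hydrolysis of the N-metallo imine then returns aldehyde 28.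

Step 17. What may go wrong: in adduct 28 boron on C6 is anti-periplanar to the C7–O lactone bond, so once a nucleophile adds to boron, deborylative elimination with opening of the lactone can outrun the oxidative 1,2-shift; prolonged base could also let O19 attack C20. Fallback, from 28 back to 30: the elimination is made deliberate and the oxygen pattern is rebuilt along the presumed biogenetic line. K2CO3/MeOH on 28 gives the Δ6-ene carboxylic acid F5 (aryl acetate lost). Upjohn dihydroxylation (OsO4 cat., NMO) from the open α-face gives the 6α,7α-diol acid F6. Catalytic TsOH ionises the electron-rich benzylic C7–OH, and capture by the β-oriented C20 carboxyl closes the 20,7β-lactone with 6α-OH retained, giving the 19-oxo lactone F7. Borohydride reduction of F7 gives 30.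

Step 8. What may go wrong: the stoichiometric, very hindered aluminium reagent may give competing hydride shift (α-siloxy ketone), chloride participation, or incomplete chirality transfer. Fallback, from 16 back to 20: the quaternary centre is made by epoxide opening instead of a 1,2-shift. Sharpless epoxidation of 16 with L-(+)-diethyl tartrate gives the (2S,3S)-epoxy alcohol F8. Diethyl(ethynyl)aluminium opens it at the tertiary C3 with inversion to the ethynyl diol F9. NaIO4 cleavage gives the quaternary ynal F10, NaBH4 gives the alcohol F11, and TBSCl gives the silyl ether F12. Zirconocene-catalysed hydroboration of the terminal alkyne with pinacolborane then gives E-alkenylboronate 20.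

**Further compounds**
F1 | step 16 | TMSE (6S,7E)-6-cyano-2-[3-(methoxymethoxy)-4-isopropyl-5-(TIPS-oxy)phenyl]-6-methyl-8-(Bpin)oct-7-enoate | CC(C)c1c(OCOC)cc(cc1O[Si](C(C)C)(C(C)C)C(C)C)C(CCC[C@](C)(C#N)/C=C/B1OC(C)(C)C(C)(C)O1)C(=O)OCC[Si](C)(C)C
F2 | step 16 | (6S,7E)-6-cyano-2-[3-hydroxy-5-(methoxymethoxy)-4-isopropylphenyl]-6-methyl-8-(Bpin)oct-7-enoic acid | CC(C)c1c(OCOC)cc(cc1O)C(CCC[C@](C)(C#N)/C=C/B1OC(C)(C)C(C)(C)O1)C(=O)O
F3 | step 16 | (6S,7E)-6-cyano-2-[2-formyl-3-hydroxy-5-(methoxymethoxy)-4-isopropylphenyl]-6-methyl-8-(Bpin)oct-7-enoic acid | CC(C)c1c(OCOC)cc(C(CCC[C@](C)(C#N)/C=C/B2OC(C)(C)C(C)(C)O2)C(=O)O)c(C=O)c1O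
F4 | step 16 | 14-acetoxy-12-(methoxymethoxy)-6α-(Bpin)-20,7β-olido-abieta-8,11,13-triene-19-nitrile | CC(C)c1c(OCOC)cc2c(c1OC(C)=O)[C@H]1OC(=O)[C@@]23CCC[C@](C)(C#N)[C@@H]3[C@H]1B1OC(C)(C)C(C)(C)O1
F5 | step 17 | 14-hydroxy-12-(methoxymethoxy)-19-oxoabieta-6,8,11,13-tetraen-20-oic acid | CC(C)c1c(OCOC)cc2c(c1O)C=C[C@H]3[C@@](C)(C=O)CCC[C@]23C(=O)O
F6 | step 17 | 6α,7α,14-trihydroxy-12-(methoxymethoxy)-19-oxoabieta-8,11,13-trien-20-oic acid | CC(C)c1c(OCOC)cc2c(c1O)[C@H](O)[C@H](O)[C@H]3[C@@](C)(C=O)CCC[C@]23C(=O)O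
F7 | step 17 | 6α,14-dihydroxy-12-(methoxymethoxy)-19-oxoabieta-8,11,13-trien-20,7β-olide | CC(C)c1c(OCOC)cc2c(c1O)[C@H]1OC(=O)[C@@]23CCC[C@](C)(C=O)[C@@H]3[C@H]1O
F8 | step 8 | [(2S,3S)-3-(3-chloropropyl)-3-methyloxiran-2-yl]methanol | OC[C@@H]1O[C@@]1(C)CCCCl
F9 | step 8 | 3-(3-chloropropyl)-3-methylpent-4-yne-1,2-diol (C3 inverted relative to F8) | OC[C@H](O)[C@@](C)(CCCCl)C#C
F10 | step 8 | 2-(3-chloropropyl)-2-methylbut-3-ynal | ClCCC[C@](C)(C=O)C#C
F11 | step 8 | 2-(3-chloropropyl)-2-methylbut-3-yn-1-ol | ClCCC[C@](C)(CO)C#C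
F12 | step 8 | tert-butyl{[2-(3-chloropropyl)-2-methylbut-3-yn-1-yl]oxy}dimethylsilane | ClCCC[C@](C)(CO[Si](C)(C)C(C)(C)C)C#C
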